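The earlier runs and the new flask were generated by integration for substances that don't exist, and the scatter is random.

Stand at the vessel: partner lies stirred in it, substrate runs in, and the clock goes on.

| flask | substrate | partner | temperature | remark | time |
|---|---|---|---|---|---|
| maple | 1.4 M (fed, over 20 s) | 1.12 M | 0 °C | run made earlier; the fed solution adds 0.10 times the starting volume |  |
| ash | 1.9 M (fed, over 20 s) | 1.12 M | 0 °C | run made earlier; the fed solution adds 0.10 times the starting volume |  |
| south-west | 0.93 M (fed, over 20 s) | 1.12 M |  | at 0 °C until 20 s, from then on at 20 °C; the fed solution adds 0.10 times the starting volume | 20 min |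
| south | 0.93 M (fed, over 20 s) | 0.400 M |  | at 0 °C throughout; the fed solution adds 0.10 times the starting volume | 10 min |

| run | time / min | product / % | substrate / % |
|---|---|---|---|
| maple | 0.333 | 4.0 | 96.9 |
| maple | 0.500 | 8.1 | 92.8 |
| maple | 0.667 | 10.4 | 88.9 |
| maple | 1.00 | 16.6 | 82.5 |
| maple | 1.50 | 24.0 | 76.1 |
| maple | 2.50 | 32.6 | 67.6 |
| maple | 4.00 | 41.0 | 59.2 |
| ash | 0.200 | 1.2 | 58.9 |
| ash | 0.667 | 13.2 | 86.2 |
| ash | 1.00 | 20.3 | 80.5 |
| ash | 1.50 | 26.9 | 73.7 |
| ash | 2.50 | 34.3 | 65.4 |
| ash | 3.00 | 37.4 | 61.8 |
| ash | 4.00 | 41.7 | 58.2 |

(standard deviation of a reading: 0.5 percentage points)

- every charge counts on the volume at the start, and the solution that is fed holds the whole dose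
- the numbers in the tables scatter by 0.5 percentage points (one standard deviation)
- the earlier runs do not show what temperature does; that part of a forecast is a guess
- percentages count the whole charge, also what has not yet gone in

- the flask that ends with the higher amount of product, in percent of the substrate charged, or "neither" when 2 percentage points or less lies between them (south-west / south / neither)
- final product, as a percentage of the substrate charged, in south-west
- final product, as a percentage of the substrate charged, in south

Read the two runs first. Take maple and ash between 0.667 min and 2.50 min, replace each curve by its mean over that stretch, and count one partner lost per product. Then divide the rate of product by the substrate fraction squared, by the substrate charge and by mean partner, both per volume after the feed. Maple gives 0.00348 M⁻² s⁻¹ and ash 0.00318 M⁻² s⁻¹. Ash over maple stands at 0.914, where the first power of substrate gives 1.20. Keep the square, and keep the mean of the two, 0.00333 M⁻² s⁻¹, as the mean-partner constant.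

Hold partner at its mean and the curve integrates: the substrate fraction left is the reciprocal of one plus clock over θ. Here θ, the time for substrate to fall to half, is the reciprocal of the constant times substrate charge times mean partner.

Now climb the times. In south, partner is the limiting reagent, with a ceiling of 43.0% if each product takes one partner, so try 28.7% product. In south-west, try 66.7%. The feed, 20 s, is far shorter than south-west's cold θ of 8.04 min, so start the clock at mid-feed. Next comes south's 10 min, and above it south's θ of 24.4 min. The reckoning therefore puts south at 28.7%, which returns the trial. With the cold constant, the reckoning puts south-west at 71.2%, above its trial. What 20 °C adds is a guess, so commit to these two figures, south-west ahead.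

The forecast names south-west, with 85% there and 28% in south, taking the warming as “a guess, about fourfold”. On south-west it stands above this reckoning.

The flasks give 62.3% in south-west and 25.8% in south, so south-west ends higher.

    partner → decomposed reagent (k = 5.50 × 10⁻⁴ s⁻¹, Ea = 75.0 kJ mol⁻¹)
    substrate + partner → product, rate k2*[substrate]^2*[partner] (k = 0.00390 M⁻² s⁻¹, Ea = 56.0 kJ mol⁻¹)
    (constants at 0 °C)

South-west ends below its cold reckoning, holding 0.00882% of its partner and 0.492 M decomposed reagent at 20.0 min. South lies 2.9 percentage points under its figure. Take the neighbour, south with 1.6 M partner, where substrate sets the ceiling: try 66.7%, and the same constant gives θ of 5.05 min and 66.1% product. That flask gives 63.4%, 2.7 points lower, with 42.6% of its partner left and 0.299 M decomposed reagent at 10.0 min.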